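**Plan**

1. Retrosynthetic cuts, in order: the Si–O bond masking the allylic alcohol; the bond from C3 of the furan-2(5H)-one ring to its side-chain CH2 (B-alkyl Suzuki); both CH–CH2OAc bonds (each CH2O carbon is inserted into a C–B bond and then oxidised).
2. This exposes a 1,5-bis(secondary boronic ester), which is cut at the CH2–CH(B) bond on each side of the central (CH2)3 tether.
3. Enabling feature: each stereocentre is a CH carrying one CH2OAc branch and two CH2 chains, and the two CH atoms sit 1,5 across three CH2 groups. Each CH is therefore a carbenoid carbon inserted into one C–B bond of a propane-1,3-diyl diboron, and the boron later becomes the CH2O branch.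
4. Forward: carbamates 7 (Z-alkene) and 9 are made; lithiated 9 is inserted into diboron 11 to give 14; lithiated 7 is inserted into the primary C–B bond of 14 (fragment union). Double CH2 insertion/oxidation, acetylation, hydroboration/Suzuki coupling with the preformed butenolide ring and desilylation follow.
5. Stereochemistry: both CH centres (R,R) are set by reagent control (s-BuLi/(+)-sparteine deprotonation, retentive borylation, invertive 1,2-shift); the Z-alkene comes from a Still–Gennari olefination.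

Key step: step 9

Remark: the sense of induction is taken as the mirror image of the established course with (−)-sparteine, i.e. s-BuLi/(+)-sparteine removes the pro-R α-proton of an O-alkyl carbamate, boron enters with retention and the 1,2-shift inverts the carbon.

**Route**

Step 1
Reactants: 1 butane-1,4-diol
Product: 2 4-hydroxybutyl N,N-diisopropylcarbamate
Conditions: i-Pr2NCOCl (1 equiv), 1 (3 equiv), Et3N, CH2Cl2, reflux
Reagents that add atoms: N,N-diisopropylcarbamoyl chloride, CC(C)N(C(C)C)C(Cl)=O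
Why: O-carbamoylation of an alcohol with a carbamoyl chloride, the excess of the symmetrical diol holding the reaction at the mono-carbamate.

Step 2
Reactants: 2 4-hydroxybutyl N,N-diisopropylcarbamate
Product: 3 4-oxobutyl N,N-diisopropylcarbamate
Conditions: TEMPO (10 mol %), PhI(OAc)2 (1.1 equiv), CH2Cl2, rt
Reagents that add atoms: none
Why: TEMPO/PhI(OAc)2 (oxoammonium) oxidation of a primary alcohol stops at the aldehyde and does not touch the carbamate.

Step 3
Reactants: 3 4-oxobutyl N,N-diisopropylcarbamate; 4 ethyl 2-[bis(2,2,2-trifluoroethoxy)phosphoryl]propanoate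
Product: 5 ethyl (Z)-6-[(diisopropylcarbamoyl)oxy]-2-methylhex-2-enoate
Conditions: 4, KN(SiMe3)2, 18-crown-6, THF, −78 °C; then 3
Reagents that add atoms: none
Why: Still–Gennari olefination, in which the electron-poor trifluoroethyl phosphonate eliminates fast from the kinetic adduct under dissociating conditions, should give the Z-trisubstituted enoate (chain cis to the ester).

Step 4
Reactants: 5 ethyl (Z)-6-[(diisopropylcarbamoyl)oxy]-2-methylhex-2-enoate
Product: 6 (Z)-6-hydroxy-5-methylhex-4-en-1-yl N,N-diisopropylcarbamate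
Conditions: i-Bu2AlH (2.5 equiv), CH2Cl2, −78 °C; aq. KNaC4H4O6 work-up
Reagents that add atoms: none
Why: 1,2-reduction of the enoate by i-Bu2AlH at low temperature should give the allylic alcohol with the Z geometry kept, the hindered diisopropylcarbamate being inert under these conditions.

Step 5
Reactants: 6 (Z)-6-hydroxy-5-methylhex-4-en-1-yl N,N-diisopropylcarbamate
Product: 7 (Z)-6-[(tert-butyldimethylsilyl)oxy]-5-methylhex-4-en-1-yl N,N-diisopropylcarbamate
Conditions: TBSCl, imidazole, CH2Cl2, rt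
Reagents that add atoms: tert-butyldimethylsilyl chloride, CC(C)(C)[Si](C)(C)Cl
Why: standard silylation of a primary allylic alcohol, which marks this oxygen as different from the two that will become acetates.

Step 6
Reactants: 8 but-3-en-1-ol
Product: 9 but-3-en-1-yl N,N-diisopropylcarbamate
Conditions: i-Pr2NCOCl, Et3N, CH2Cl2, reflux
Reagents that add atoms: N,N-diisopropylcarbamoyl chloride, CC(C)N(C(C)C)C(Cl)=O
Why: O-carbamoylation of a primary alcohol installs the directing and leaving group needed for α-lithiation and 1,2-migration.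

Step 7
Reactants: 10 2-allyl-4,4,5,5-tetramethyl-1,3,2-dioxaborolane (allylboronic acid pinacol ester)
Product: 11 2,2'-(propane-1,3-diyl)bis(4,4,5,5-tetramethyl-1,3,2-dioxaborolane)
Conditions: HBpin (1.2 equiv), [Ir(cod)Cl]2 (1.5 mol %), dppm (3 mol %), CH2Cl2, rt
Reagents that add atoms: pinacolborane, B1OC(C)(C)C(C)(C)O1
Why: iridium-catalysed hydroboration of a terminal alkene with pinacolborane is anti-Markovnikov, so boron should go to the terminal carbon and give the symmetrical 1,3-diboron.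

Step 8
Reactants: 9 but-3-en-1-yl N,N-diisopropylcarbamate; 11 2,2'-(propane-1,3-diyl)bis(4,4,5,5-tetramethyl-1,3,2-dioxaborolane)
Product: 14 (R)-2,2'-(hept-6-ene-1,4-diyl)bis(4,4,5,5-tetramethyl-1,3,2-dioxaborolane), via lithiated carbamate 12 (not isolated), via boronate complex 13 (not isolated)
Conditions: 9 (1.0 equiv), (+)-sparteine (1.2 equiv), s-BuLi (1.15 equiv), Et2O, −78 °C, 5 h; 11 (3 equiv), −78 °C, 1 h; MgBr2·OEt2, reflux, 16 h
Reagents that add atoms: none
Why: lithiation–borylation, in which carbamate-directed Hoppe deprotonation removes the pro-R α-proton, one of the two equivalent primary borons of 11 (in excess to suppress double reaction) captures the carbanion with retention, and the MgBr2-promoted 1,2-shift of the CH2 group with loss of the carbamate inverts that carbon, so the stereocentre is set by the diamine alone.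

Step 9
Reactants: 7 (Z)-6-[(tert-butyldimethylsilyl)oxy]-5-methylhex-4-en-1-yl N,N-diisopropylcarbamate; 14 (R)-2,2'-(hept-6-ene-1,4-diyl)bis(4,4,5,5-tetramethyl-1,3,2-dioxaborolane)
Product: 17 tert-butyldimethyl{[(2Z,6R,10R)-2-methyl-6,10-bis(4,4,5,5-tetramethyl-1,3,2-dioxaborolan-2-yl)trideca-2,12-dien-1-yl]oxy}silane, via lithiated carbamate 15 (not isolated), via boronate complex 16 (not isolated)
Conditions: 7 (1.0 equiv), (+)-sparteine (1.2 equiv), s-BuLi (1.1 equiv), Et2O, −78 °C, 5 h; 14 (1.1 equiv), −78 °C, 2 h; MgBr2·OEt2, reflux, 16 h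
Reagents that add atoms: none
Why: s-BuLi/(+)-sparteine removes the pro-R α-proton of 7 to give the configurationally stable carbenoid 15, which is captured with retention by the primary boron of 14 to give boronate 16; on warming with MgBr2 the CH2 group on boron shifts anti-periplanar to the departing carbamate, forming the CH2–CH bond with inversion at the carbenoid carbon. The closest known reaction type is the lithiation–borylation of primary alkyl pinacol boronic esters with sparteine-bound lithiated carbamates, including its site-selective use on bis(boronic esters) at the primary boron. No ring is closed. The new stereocentre is controlled only by the diamine (relayed through retention then inversion), so the remote centre already in 14 neither helps nor interferes. The step needs site selectivity for the CH2–B over the CH–B of 14, which the bulk of the sparteine-bound carbenoid against the α-branched boron and the slight excess of 14 should secure. It also needs α-deprotonation in preference to attack at the allylic silyl ether, which the carbamate-directed lithiation at −78 °C in Et2O should secure.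

Step 10
Reactants: 17 tert-butyldimethyl{[(2Z,6R,10R)-2-methyl-6,10-bis(4,4,5,5-tetramethyl-1,3,2-dioxaborolan-2-yl)trideca-2,12-dien-1-yl]oxy}silane
Product: 19 (2R,6R)-2-allyl-6-[(Z)-5-[(tert-butyldimethylsilyl)oxy]-4-methylpent-3-en-1-yl]heptane-1,7-diol, via bis(boronic ester) 18 (not isolated)
Conditions: BrCH2Cl (6 equiv), n-BuLi (5 equiv), Et2O, −78 °C to rt; then 2 M NaOH, 30% H2O2, THF, 0 °C to rt
Reagents that add atoms: bromochloromethane, ClCBr; hydrogen peroxide, OO
Why: Matteson homologation (chloromethyllithium made in situ adds to each boron at −78 °C and the secondary alkyl group shifts from boron to CH2 with retention on warming) followed by stereoretentive oxidation of both primary C–B bonds should give both hydroxymethyl branches at once without touching either stereocentre.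

Step 11
Reactants: 19 (2R,6R)-2-allyl-6-[(Z)-5-[(tert-butyldimethylsilyl)oxy]-4-methylpent-3-en-1-yl]heptane-1,7-diol
Product: 20 (2R,6R)-2-allyl-6-[(Z)-5-[(tert-butyldimethylsilyl)oxy]-4-methylpent-3-en-1-yl]heptane-1,7-diyl diacetate
Conditions: Ac2O, pyridine, DMAP (cat.), CH2Cl2, 0 °C to rt
Reagents that add atoms: acetic anhydride, CC(=O)OC(C)=O
Why: DMAP-catalysed acylation converts both primary alcohols into acetates while the third oxygen stays silylated.

Step 12
Reactants: 20 (2R,6R)-2-allyl-6-[(Z)-5-[(tert-butyldimethylsilyl)oxy]-4-methylpent-3-en-1-yl]heptane-1,7-diyl diacetate; 21 3-bromofuran-2(5H)-one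
Product: 23 (2R,6R)-2-[(Z)-5-[(tert-butyldimethylsilyl)oxy]-4-methylpent-3-en-1-yl]-6-[3-(2-oxo-2,5-dihydrofuran-3-yl)propyl]heptane-1,7-diyl diacetate, via alkylborane 22 (not isolated)
Conditions: 9-BBN-H (1.5 equiv), THF, 0 °C to rt; then 21 (1.5 equiv), PdCl2(dppf) (5 mol %), AsPh3 (10 mol %), K3PO4 (aq., 3 equiv), DMF, rt
Reagents that add atoms: none
Why: 9-BBN should hydroborate the monosubstituted alkene in preference to the trisubstituted one, and the primary alkylborane then undergoes B-alkyl Suzuki–Miyaura coupling at the α-bromo enoate C–Br bond, catalysed by zerovalent palladium formed in situ from PdCl2(dppf), under a mild base that spares acetates, silyl ether and lactone.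

Step 13
Reactants: 23 (2R,6R)-2-[(Z)-5-[(tert-butyldimethylsilyl)oxy]-4-methylpent-3-en-1-yl]-6-[3-(2-oxo-2,5-dihydrofuran-3-yl)propyl]heptane-1,7-diyl diacetate
Product: 24 (2R,6R)-2-[(Z)-5-hydroxy-4-methylpent-3-en-1-yl]-6-[3-(2-oxo-2,5-dihydrofuran-3-yl)propyl]heptane-1,7-diyl diacetate
Conditions: HF·pyridine, pyridine, THF, 0 °C to rt
Reagents that add atoms: none
Why: fluoride cleavage of the primary allylic silyl ether under buffered conditions should leave both acetates and the butenolide intact, acyl migration being excluded by the long tether.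

**Compound list**

1 | butane-1,4-diol | OCCCCO | starting material
2 | 4-hydroxybutyl N,N-diisopropylcarbamate | CC(C)N(C(C)C)C(=O)OCCCCO | intermediate
3 | 4-oxobutyl N,N-diisopropylcarbamate | CC(C)N(C(C)C)C(=O)OCCCC=O | intermediate
4 | ethyl 2-[bis(2,2,2-trifluoroethoxy)phosphoryl]propanoate | CCOC(=O)C(C)P(=O)(OCC(F)(F)F)OCC(F)(F)F | starting material
5 | ethyl (Z)-6-[(diisopropylcarbamoyl)oxy]-2-methylhex-2-enoate | CCOC(=O)/C(C)=C\CCCOC(=O)N(C(C)C)C(C)C | intermediate
6 | (Z)-6-hydroxy-5-methylhex-4-en-1-yl N,N-diisopropylcarbamate | CC(C)N(C(C)C)C(=O)OCCC/C=C(/C)CO | intermediate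
7 | (Z)-6-[(tert-butyldimethylsilyl)oxy]-5-methylhex-4-en-1-yl N,N-diisopropylcarbamate | CC(C)N(C(C)C)C(=O)OCCC/C=C(/C)CO[Si](C)(C)C(C)(C)C | intermediate
8 | but-3-en-1-ol | C=CCCO | starting material
9 | but-3-en-1-yl N,N-diisopropylcarbamate | C=CCCOC(=O)N(C(C)C)C(C)C | intermediate
10 | 2-allyl-4,4,5,5-tetramethyl-1,3,2-dioxaborolane | C=CCB1OC(C)(C)C(C)(C)O1 | starting material
11 | 2,2'-(propane-1,3-diyl)bis(4,4,5,5-tetramethyl-1,3,2-dioxaborolane) | CC1(C)OB(CCCB2OC(C)(C)C(C)(C)O2)OC1(C)C | intermediate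
12 | (R)-1-lithiobut-3-en-1-yl N,N-diisopropylcarbamate, bound to (+)-sparteine in solution | [Li][C@H](CC=C)OC(=O)N(C(C)C)C(C)C | intermediate
13 | lithium boronate from 12 and one boron of 11: (R)-1-(diisopropylcarbamoyloxy)but-3-en-1-yl and 3-(pinacolboryl)propyl groups on a pinacol borate | C=CC[C@H](OC(=O)N(C(C)C)C(C)C)[B-]1(CCCB2OC(C)(C)C(C)(C)O2)OC(C)(C)C(C)(C)O1.[Li+] | intermediate
14 | (R)-2,2'-(hept-6-ene-1,4-diyl)bis(4,4,5,5-tetramethyl-1,3,2-dioxaborolane) | C=CC[C@@H](CCCB1OC(C)(C)C(C)(C)O1)B1OC(C)(C)C(C)(C)O1 | intermediate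
15 | (R,Z)-6-[(tert-butyldimethylsilyl)oxy]-1-lithio-5-methylhex-4-en-1-yl N,N-diisopropylcarbamate, bound to (+)-sparteine in solution | [Li][C@H](CC/C=C(/C)CO[Si](C)(C)C(C)(C)C)OC(=O)N(C(C)C)C(C)C | intermediate
16 | lithium boronate from 15 and the primary boron of 14 (secondary boronic ester unchanged) | C=CC[C@H](B1OC(C)(C)C(C)(C)O1)CCC[B-]1([C@H](CC/C=C(/C)CO[Si](C)(C)C(C)(C)C)OC(=O)N(C(C)C)C(C)C)OC(C)(C)C(C)(C)O1.[Li+] | intermediate
17 | tert-butyldimethyl{[(2Z,6R,10R)-2-methyl-6,10-bis(4,4,5,5-tetramethyl-1,3,2-dioxaborolan-2-yl)trideca-2,12-dien-1-yl]oxy}silane | C=CC[C@H](B1OC(C)(C)C(C)(C)O1)CCC[C@@H](B1OC(C)(C)C(C)(C)O1)CC/C=C(/C)CO[Si](C)(C)C(C)(C)C | intermediate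
18 | tert-butyldimethyl{[(2Z,6R,10R)-2-methyl-6,10-bis[(4,4,5,5-tetramethyl-1,3,2-dioxaborolan-2-yl)methyl]trideca-2,12-dien-1-yl]oxy}silane | C=CC[C@H](CB1OC(C)(C)C(C)(C)O1)CCC[C@@H](CB1OC(C)(C)C(C)(C)O1)CC/C=C(/C)CO[Si](C)(C)C(C)(C)C | intermediate
19 | (2R,6R)-2-allyl-6-[(Z)-5-[(tert-butyldimethylsilyl)oxy]-4-methylpent-3-en-1-yl]heptane-1,7-diol | C=CC[C@H](CO)CCC[C@@H](CO)CC/C=C(/C)CO[Si](C)(C)C(C)(C)C | intermediate
20 | (2R,6R)-2-allyl-6-[(Z)-5-[(tert-butyldimethylsilyl)oxy]-4-methylpent-3-en-1-yl]heptane-1,7-diyl diacetate | C=CC[C@H](COC(C)=O)CCC[C@@H](COC(C)=O)CC/C=C(/C)CO[Si](C)(C)C(C)(C)C | intermediate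
21 | 3-bromofuran-2(5H)-one | O=C1OCC=C1Br | starting material
22 | B-alkyl-9-borabicyclo[3.3.1]nonane from anti-Markovnikov addition of 9-BBN-H to the terminal alkene of 20 | C1CC2CCCC(C1)B2CCC[C@H](COC(C)=O)CCC[C@@H](COC(C)=O)CC/C=C(/C)CO[Si](C)(C)C(C)(C)C | intermediate
23 | (2R,6R)-2-[(Z)-5-[(tert-butyldimethylsilyl)oxy]-4-methylpent-3-en-1-yl]-6-[3-(2-oxo-2,5-dihydrofuran-3-yl)propyl]heptane-1,7-diyl diacetate | O=C1OCC=C1CCC[C@H](COC(C)=O)CCC[C@@H](COC(C)=O)CC/C=C(/C)CO[Si](C)(C)C(C)(C)C | intermediate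
24 | (2R,6R)-2-[(Z)-5-hydroxy-4-methylpent-3-en-1-yl]-6-[3-(2-oxo-2,5-dihydrofuran-3-yl)propyl]heptane-1,7-diyl diacetate | O=C1OCC=C1CCC[C@H](COC(C)=O)CCC[C@@H](COC(C)=O)CC/C=C(/C)CO | target

**Count and risks**

Total step count: 13. Longest linear sequence: 10 steps (steps 1–5 and 9–13).

Steps most likely to fail:

Step 9. The carbenoid may not distinguish well enough between the primary and the secondary boron of 14 (loss of site selectivity), giving homologation at the wrong boron or at both. Fallback: the first stereocentre is finished before the second boron exists, so the union meets a mono-boron partner. It sets out from 9. Lithiated carbamate 12 is trapped with 2-(3-chloropropyl)-4,4,5,5-tetramethyl-1,3,2-dioxaborolane and rearranged (MgBr2·OEt2, reflux) to (R)-2-(7-chlorohept-1-en-4-yl)-4,4,5,5-tetramethyl-1,3,2-dioxaborolane F1. Homologation and oxidation as in step 10 should give (R)-2-(3-chloropropyl)pent-4-en-1-ol F2. Acid-catalysed reaction with 4-methoxybenzyl trichloroacetimidate gives 1-({[(R)-2-(3-chloropropyl)pent-4-en-1-yl]oxy}methyl)-4-methoxybenzene F3. CuCl/Xantphos-catalysed borylation with B2pin2 and KOt-Bu in THF gives 2-[(R)-4-{[(4-methoxybenzyl)oxy]methyl}hept-6-en-1-yl]-4,4,5,5-tetramethyl-1,3,2-dioxaborolane F4. F4 is combined with 15 under the conditions of step 9 to give tert-butyl{[(2Z,6R,10R)-10-{[(4-methoxybenzyl)oxy]methyl}-2-methyl-6-(4,4,5,5-tetramethyl-1,3,2-dioxaborolan-2-yl)trideca-2,12-dien-1-yl]oxy}dimethylsilane F5. Homologation and oxidation as in step 10 give (2R,6R)-2-[(Z)-5-[(tert-butyldimethylsilyl)oxy]-4-methylpent-3-en-1-yl]-6-{[(4-methoxybenzyl)oxy]methyl}non-8-en-1-ol F6. DDQ (CH2Cl2, pH 7 buffer) removes the 4-methoxybenzyl group and the route is rejoined at diol 19.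

Step 12. Transmetalation of the alkylborane may be slow, so that protodeboronation and base-induced opening or isomerisation of the bromobutenolide compete with cross-coupling. Fallback: the butenolide is built by enolate alkylation and sulfoxide elimination instead of cross-coupling. It sets out from 20. Hydroboration with 9-BBN-H (through alkylborane 22) and oxidation with NaBO3·4H2O give (2R,6R)-2-[(Z)-5-[(tert-butyldimethylsilyl)oxy]-4-methylpent-3-en-1-yl]-6-(3-hydroxypropyl)heptane-1,7-diyl diacetate F7. I2, PPh3 and imidazole give (2R,6R)-2-[(Z)-5-[(tert-butyldimethylsilyl)oxy]-4-methylpent-3-en-1-yl]-6-(3-iodopropyl)heptane-1,7-diyl diacetate F8. The lithium enolate of 3-(phenylthio)dihydrofuran-2(3H)-one (LiN(SiMe3)2, THF/HMPA) is alkylated with F8 to give (2R,6R)-2-[(Z)-5-[(tert-butyldimethylsilyl)oxy]-4-methylpent-3-en-1-yl]-6-{3-[2-oxo-3-(phenylthio)tetrahydrofuran-3-yl]propyl}heptane-1,7-diyl diacetate F9 (both epimers at the lactone carbon, which is of no consequence). NaIO4 in aqueous MeOH gives the corresponding sulfoxide, (2R,6R)-2-[(Z)-5-[(tert-butyldimethylsilyl)oxy]-4-methylpent-3-en-1-yl]-6-{3-[2-oxo-3-(phenylsulfinyl)tetrahydrofuran-3-yl]propyl}heptane-1,7-diyl diacetate F10. Thermal syn-elimination (toluene, reflux) should give the endocyclic alkene and rejoins the route at 23.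

Step 8. Deprotonation of the homoallylic carbamate may partly take the allylic β-proton (elimination of the carbamate), and the symmetrical diboron may react at both ends (loss of mono-selectivity). Fallback: the roles at this stereocentre are exchanged, so that the allyl group becomes the migrating group and the tether comes from the carbamate. It sets out from 2. TBSCl and imidazole give 4-[(tert-butyldimethylsilyl)oxy]butyl N,N-diisopropylcarbamate F11. Lithiation with s-BuLi/(−)-sparteine (the mirror-image diamine is needed because the two carbon substituents have exchanged roles), addition of allylboronic ester 10 and MgBr2·OEt2-promoted migration give (R)-tert-butyldimethyl{[4-(4,4,5,5-tetramethyl-1,3,2-dioxaborolan-2-yl)hept-6-en-1-yl]oxy}silane F12. PPTS in MeOH gives (R)-4-(4,4,5,5-tetramethyl-1,3,2-dioxaborolan-2-yl)hept-6-en-1-ol F13. I2, PPh3 and imidazole give (R)-2-(7-iodohept-1-en-4-yl)-4,4,5,5-tetramethyl-1,3,2-dioxaborolane F14. CuI/PPh3-catalysed borylation with B2pin2 and LiOMe in DMF rejoins the route at 14.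

**Further compounds**

F1 | step 9 | (R)-2-(7-chlorohept-1-en-4-yl)-4,4,5,5-tetramethyl-1,3,2-dioxaborolane | C=CC[C@@H](CCCCl)B1OC(C)(C)C(C)(C)O1
F2 | step 9 | (R)-2-(3-chloropropyl)pent-4-en-1-ol | C=CC[C@@H](CCCCl)CO
F3 | step 9 | 1-({[(R)-2-(3-chloropropyl)pent-4-en-1-yl]oxy}methyl)-4-methoxybenzene | C=CC[C@@H](CCCCl)COCc1ccc(OC)cc1
F4 | step 9 | 2-[(R)-4-{[(4-methoxybenzyl)oxy]methyl}hept-6-en-1-yl]-4,4,5,5-tetramethyl-1,3,2-dioxaborolane | C=CC[C@@H](CCCB1OC(C)(C)C(C)(C)O1)COCc1ccc(OC)cc1
F5 | step 9 | tert-butyl{[(2Z,6R,10R)-10-{[(4-methoxybenzyl)oxy]methyl}-2-methyl-6-(4,4,5,5-tetramethyl-1,3,2-dioxaborolan-2-yl)trideca-2,12-dien-1-yl]oxy}dimethylsilane | C=CC[C@H](COCc1ccc(OC)cc1)CCC[C@@H](B1OC(C)(C)C(C)(C)O1)CC/C=C(/C)CO[Si](C)(C)C(C)(C)C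
F6 | step 9 | (2R,6R)-2-[(Z)-5-[(tert-butyldimethylsilyl)oxy]-4-methylpent-3-en-1-yl]-6-{[(4-methoxybenzyl)oxy]methyl}non-8-en-1-ol | C=CC[C@H](COCc1ccc(OC)cc1)CCC[C@@H](CO)CC/C=C(/C)CO[Si](C)(C)C(C)(C)C
F7 | step 12 | (2R,6R)-2-[(Z)-5-[(tert-butyldimethylsilyl)oxy]-4-methylpent-3-en-1-yl]-6-(3-hydroxypropyl)heptane-1,7-diyl diacetate | OCCC[C@H](COC(C)=O)CCC[C@@H](COC(C)=O)CC/C=C(/C)CO[Si](C)(C)C(C)(C)C
F8 | step 12 | (2R,6R)-2-[(Z)-5-[(tert-butyldimethylsilyl)oxy]-4-methylpent-3-en-1-yl]-6-(3-iodopropyl)heptane-1,7-diyl diacetate | ICCC[C@H](COC(C)=O)CCC[C@@H](COC(C)=O)CC/C=C(/C)CO[Si](C)(C)C(C)(C)C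
F9 | step 12 | (2R,6R)-2-[(Z)-5-[(tert-butyldimethylsilyl)oxy]-4-methylpent-3-en-1-yl]-6-{3-[2-oxo-3-(phenylthio)tetrahydrofuran-3-yl]propyl}heptane-1,7-diyl diacetate | O=C1OCCC1(Sc1ccccc1)CCC[C@H](COC(C)=O)CCC[C@@H](COC(C)=O)CC/C=C(/C)CO[Si](C)(C)C(C)(C)C
F10 | step 12 | (2R,6R)-2-[(Z)-5-[(tert-butyldimethylsilyl)oxy]-4-methylpent-3-en-1-yl]-6-{3-[2-oxo-3-(phenylsulfinyl)tetrahydrofuran-3-yl]propyl}heptane-1,7-diyl diacetate | O=C1OCCC1(S(=O)c1ccccc1)CCC[C@H](COC(C)=O)CCC[C@@H](COC(C)=O)CC/C=C(/C)CO[Si](C)(C)C(C)(C)C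
F11 | step 8 | 4-[(tert-butyldimethylsilyl)oxy]butyl N,N-diisopropylcarbamate | CC(C)N(C(C)C)C(=O)OCCCCO[Si](C)(C)C(C)(C)C
F12 | step 8 | (R)-tert-butyldimethyl{[4-(4,4,5,5-tetramethyl-1,3,2-dioxaborolan-2-yl)hept-6-en-1-yl]oxy}silane | C=CC[C@@H](CCCO[Si](C)(C)C(C)(C)C)B1OC(C)(C)C(C)(C)O1
F13 | step 8 | (R)-4-(4,4,5,5-tetramethyl-1,3,2-dioxaborolan-2-yl)hept-6-en-1-ol | C=CC[C@@H](CCCO)B1OC(C)(C)C(C)(C)O1
F14 | step 8 | (R)-2-(7-iodohept-1-en-4-yl)-4,4,5,5-tetramethyl-1,3,2-dioxaborolane | C=CC[C@@H](CCCI)B1OC(C)(C)C(C)(C)O1
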